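## Retrosynthetic overview
1. The last two operations are hydrogenolysis of a 2'-O-benzyl ether and, before it, chelation-directed cleavage of the 5-O-methyl ether of a fully O-alkylated 3-methoxyflavone.
2. The 3-OMe group comes from O-methylation of a flavonol, which is made by epoxidation and isomerisation of the C2=C3 bond of the parent flavone.
3. Ring C is the only ring that is built. It is closed by oxidative oxa-Michael cyclisation of a 2'-hydroxychalcone; rings A and B are bought as benzenoid aldehydes.
4. The key C-C disconnection is the chalcone Cα=Cβ bond, formed by intermolecular Claisen-Schmidt aldol condensation of a ring A methyl ketone with a ring B aldehyde.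
5. The ring A ketone comes from 2,3,4-trimethoxybenzaldehyde by two Baeyer-Villiger oxygenations (with methylation and formylation between them) and ortho-acetylation. The ring B aldehyde comes from benzylation of 2-hydroxy-4-methoxybenzaldehyde.

Assumption: the target has no stereocentre, stereogenic axis or stereogenic double bond. It is achiral, so no enantiocontrol is needed, and the racemic centres of the transient intermediates are all destroyed again.

## Route

Step 1
Reactants: 1 2,3,4-trimethoxybenzaldehyde
Product: 3 2,3,4-trimethoxyphenol, via 2,3,4-trimethoxyphenyl formate 2 (not isolated)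
Conditions: mCPBA (1.3 equiv), CH2Cl2, 0 °C to rt; then cat. conc. HCl, MeOH, rt
Reagents that add atoms: mCPBA (3-chloroperoxybenzoic acid) OOC(=O)c1cccc(Cl)c1
Why: In this Baeyer-Villiger (Dakin-type) oxidation the aryl group, activated by ortho and para methoxy donors, migrates in preference to hydride, and the labile aryl formate is then transesterified by acidic methanol so the free phenol never meets the peracid.

Step 2
Reactants: 3 2,3,4-trimethoxyphenol
Product: 4 1,2,3,4-tetramethoxybenzene
Conditions: MeI, K2CO3, acetone, reflux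
Reagents that add atoms: iodomethane CI
Why: This is a Williamson O-methylation (SN2 of the phenoxide on MeI), and no other nucleophilic site is present.

Step 3
Reactants: 4 1,2,3,4-tetramethoxybenzene
Product: 6 2,3,4,5-tetramethoxybenzaldehyde, via iminium salt 5 (not isolated)
Conditions: POCl3 (1.5 equiv), DMF, 0 to 80 °C; then ice-water, rt
Reagents that add atoms: N,N-dimethylformamide CN(C)C=O; water O
Why: In this Vilsmeier-Haack formylation the two free positions of the symmetric arene are equivalent and each lies ortho and para to methoxy donors, and the product aldehyde deactivates the ring against a second formylation.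

Step 4
Reactants: 6 2,3,4,5-tetramethoxybenzaldehyde
Product: 8 2,3,4,5-tetramethoxyphenol, via 2,3,4,5-tetramethoxyphenyl formate 7 (not isolated)
Conditions: mCPBA (1.2 equiv), CH2Cl2, 0 °C to rt; then cat. conc. HCl, MeOH, rt, N2
Reagents that add atoms: mCPBA (3-chloroperoxybenzoic acid) OOC(=O)c1cccc(Cl)c1
Why: A second Baeyer-Villiger oxidation with aryl migration works for the same reason as in step 1, and acidic rather than basic release of the very electron-rich phenol avoids air oxidation to a quinone.

Step 5
Reactants: 8 2,3,4,5-tetramethoxyphenol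
Product: 10 2-hydroxy-3,4,5,6-tetramethoxyacetophenone, via BF2 chelate 9 (not isolated)
Conditions: AcOH, BF3·OEt2 (3 equiv), 85 °C, 3 h; then aq. EtOH, 60 °C
Reagents that add atoms: acetic acid CC(=O)O
Why: This Lewis-acid-mediated Friedel-Crafts (Fries-type) C-acetylation can only occur at the single free ring position ortho to the phenol, and the product is held as a BF2 chelate that is hydrolysed on work-up.

Step 6
Reactants: 11 2-hydroxy-4-methoxybenzaldehyde
Product: 12 2-(benzyloxy)-4-methoxybenzaldehyde
Conditions: BnBr, K2CO3, DMF, 60 °C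
Reagents that add atoms: benzyl bromide BrCc1ccccc1
Why: This Williamson benzylation installs on the only phenol a group that withstands strong base, I2/DMSO, DMDO and MeI and is removed under neutral conditions at the end.

Step 7
Reactants: 10 2-hydroxy-3,4,5,6-tetramethoxyacetophenone; 12 2-(benzyloxy)-4-methoxybenzaldehyde
Product: 14 (E)-2-benzyloxy-2'-hydroxy-4,3',4',5',6'-pentamethoxychalcone, via aldol adduct 13 (not isolated)
Conditions: KOH (50% aq, 10 equiv), EtOH, rt, 48 h; then 2 M HCl
Reagents that add atoms: none
Why: In this Claisen-Schmidt crossed aldol condensation only the methyl ketone can enolise and only the aldehyde is a good acceptor, and E1cB dehydration of the racemic aldol gives the conjugated E-enone under thermodynamic control, so no stereocentre persists.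

Step 8
Reactants: 14 (E)-2-benzyloxy-2'-hydroxy-4,3',4',5',6'-pentamethoxychalcone
Product: 16 2'-benzyloxy-5,6,7,8,4'-pentamethoxyflavone, via flavanone 15 (not isolated)
Conditions: I2 (10 mol %), DMSO, 130 °C, 3 h
Reagents that add atoms: none
Why: In this iodine-catalysed oxidative cyclisation an intramolecular oxa-Michael addition closes ring C to the racemic flavanone, which is α-iodinated and loses HI, while DMSO re-oxidises HI to I2 and the benzyl and methyl ethers stay inert.

Step 9
Reactants: 16 2'-benzyloxy-5,6,7,8,4'-pentamethoxyflavone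
Product: 18 2'-benzyloxy-3-hydroxy-5,6,7,8,4'-pentamethoxyflavone, via flavone 2,3-epoxide 17 (not isolated)
Conditions: DMDO (ca. 0.08 M in acetone, 3 equiv), CH2Cl2, 0 °C to rt; then cat. p-TsOH·H2O, CH2Cl2, rt
Reagents that add atoms: dimethyldioxirane CC1(C)OO1
Why: Epoxidation of the enol-ether-like C2=C3 bond with a neutral oxidant and acid-catalysed epoxide-to-enol isomerisation gives the flavonol while avoiding the aurone formation that alkaline peroxide oxidation causes with 6'-alkoxychalcones.

Step 10
Reactants: 18 2'-benzyloxy-3-hydroxy-5,6,7,8,4'-pentamethoxyflavone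
Product: 19 2'-benzyloxy-3,5,6,7,8,4'-hexamethoxyflavone
Conditions: MeI, K2CO3, acetone, reflux
Reagents that add atoms: iodomethane CI
Why: This is a Williamson O-methylation of the acidic enolic 3-OH, which is the only free hydroxyl group in the molecule.

Step 11
Reactants: 19 2'-benzyloxy-3,5,6,7,8,4'-hexamethoxyflavone
Product: 21 2'-benzyloxy-5-hydroxy-3,6,7,8,4'-pentamethoxyflavone, via AlCl2 chelate 20 (not isolated)
Conditions: AlCl3 (5 equiv), MeCN, 60 °C, 1-2 h; then 2 M HCl, 60 °C, 20 min
Reagents that add atoms: none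
Why: In this chelation-controlled aryl methyl ether cleavage aluminium sits in a six-membered chelate between the C4 carbonyl and the peri 5-oxygen so that chloride attacks only that methyl group, while the Lewis acid, levelled by the donor solvent MeCN, leaves the non-chelating ethers, the less well chelated 3-OMe and the benzyl ether intact.

Step 12
Reactants: 21 2'-benzyloxy-5-hydroxy-3,6,7,8,4'-pentamethoxyflavone
Product: 22 5,2'-dihydroxy-3,6,7,8,4'-pentamethoxyflavone
Conditions: H2 (1 atm), 10% Pd/C, EtOAc/MeOH, rt
Reagents that add atoms: none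
Why: Catalytic hydrogenolysis cleaves the benzylic C-O bond, and the tetrasubstituted vinylogous-ester C2=C3 bond and the aryl methyl ethers are not reduced at 1 atm and rt.

## Compound list
1 | 2,3,4-trimethoxybenzaldehyde | COc1ccc(C=O)c(OC)c1OC | starting material
2 | 2,3,4-trimethoxyphenyl formate (not isolated) | COc1ccc(OC=O)c(OC)c1OC | intermediate
3 | 2,3,4-trimethoxyphenol | COc1ccc(O)c(OC)c1OC | intermediate
4 | 1,2,3,4-tetramethoxybenzene | COc1ccc(OC)c(OC)c1OC | intermediate
5 | N,N-dimethyl-(2,3,4,5-tetramethoxybenzylidene)iminium dichlorophosphate (not isolated) | COc1cc(C=[N+](C)C)c(OC)c(OC)c1OC.[O-]P(=O)(Cl)Cl | intermediate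
6 | 2,3,4,5-tetramethoxybenzaldehyde | COc1cc(C=O)c(OC)c(OC)c1OC | intermediate
7 | 2,3,4,5-tetramethoxyphenyl formate (not isolated) | COc1cc(OC=O)c(OC)c(OC)c1OC | intermediate
8 | 2,3,4,5-tetramethoxyphenol | COc1cc(O)c(OC)c(OC)c1OC | intermediate
9 | difluoroboron (BF2) chelate of 2-hydroxy-3,4,5,6-tetramethoxyacetophenone (not isolated) | CC1=[O+][B-](F)(F)Oc2c(OC)c(OC)c(OC)c(OC)c21 | intermediate
10 | 2-hydroxy-3,4,5,6-tetramethoxyacetophenone | CC(=O)c1c(O)c(OC)c(OC)c(OC)c1OC | intermediate
11 | 2-hydroxy-4-methoxybenzaldehyde | COc1ccc(C=O)c(O)c1 | starting material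
12 | 2-(benzyloxy)-4-methoxybenzaldehyde | COc1ccc(C=O)c(OCc2ccccc2)c1 | intermediate
13 | 3-[2-(benzyloxy)-4-methoxyphenyl]-3-hydroxy-1-(2-hydroxy-3,4,5,6-tetramethoxyphenyl)propan-1-one, racemic (not isolated) | COc1ccc(C(O)CC(=O)c2c(O)c(OC)c(OC)c(OC)c2OC)c(OCc2ccccc2)c1 | intermediate
14 | (E)-3-[2-(benzyloxy)-4-methoxyphenyl]-1-(2-hydroxy-3,4,5,6-tetramethoxyphenyl)prop-2-en-1-one (the chalcone) | COc1ccc(/C=C/C(=O)c2c(O)c(OC)c(OC)c(OC)c2OC)c(OCc2ccccc2)c1 | intermediate
15 | 2-[2-(benzyloxy)-4-methoxyphenyl]-5,6,7,8-tetramethoxychroman-4-one, racemic (not isolated) | COc1ccc(C2CC(=O)c3c(OC)c(OC)c(OC)c(OC)c3O2)c(OCc2ccccc2)c1 | intermediate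
16 | 2'-benzyloxy-5,6,7,8,4'-pentamethoxyflavone | COc1ccc(-c2cc(=O)c3c(OC)c(OC)c(OC)c(OC)c3o2)c(OCc2ccccc2)c1 | intermediate
17 | 2,3-epoxide of 16, racemic (not isolated) | COc1ccc(C23OC2C(=O)c2c(OC)c(OC)c(OC)c(OC)c2O3)c(OCc2ccccc2)c1 | intermediate
18 | 2'-benzyloxy-3-hydroxy-5,6,7,8,4'-pentamethoxyflavone | COc1ccc(-c2oc3c(OC)c(OC)c(OC)c(OC)c3c(=O)c2O)c(OCc2ccccc2)c1 | intermediate
19 | 2'-benzyloxy-3,5,6,7,8,4'-hexamethoxyflavone | COc1ccc(-c2oc3c(OC)c(OC)c(OC)c(OC)c3c(=O)c2OC)c(OCc2ccccc2)c1 | intermediate
20 | 5-O-AlCl2 chelate (Al bridging O-5 and the C4 carbonyl oxygen) of 21 (not isolated) | COC1=C(c2ccc(OC)cc2OCc2ccccc2)Oc2c(OC)c(OC)c(OC)c3O[Al-](Cl)(Cl)[O+]=C1c23 | intermediate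
21 | 2'-benzyloxy-5-hydroxy-3,6,7,8,4'-pentamethoxyflavone | COc1ccc(-c2oc3c(OC)c(OC)c(OC)c(O)c3c(=O)c2OC)c(OCc2ccccc2)c1 | intermediate
22 | 5,2'-dihydroxy-3,6,7,8,4'-pentamethoxyflavone (achiral) | COc1ccc(-c2oc3c(OC)c(OC)c(OC)c(O)c3c(=O)c2OC)c(O)c1 | target

## Step count and risks
Total step count: 12.
Longest linear sequence: 11 steps (steps 1-5 and 7-12, from 1 to 22). Step 6 is a one-step side branch.

**Step 7, aldol condensation.**
- The risk is a slow or incomplete reaction, because the ketone carries two ortho substituents and the aldehyde is electron-rich and ortho-substituted.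
- Partial ring closure of 14 to the flavanone is harmless, since step 8 converts both compounds.
- The fallback sets out from 10 and 12 and comes back at 16. It replaces the aldol by an intermolecular Claisen-type C-acylation.
- Aldehyde 12 is oxidised (NaClO2, NaH2PO4, 2-methyl-2-butene, t-BuOH/H2O) to 2-(benzyloxy)-4-methoxybenzoic acid F1.
- (COCl)2 with cat. DMF in CH2Cl2 converts the acid into 2-(benzyloxy)-4-methoxybenzoyl chloride F2.
- Ketone 10 is deprotonated twice with LiN(SiMe3)2 (3.2 equiv, THF, -78 °C) to the dilithium enolate-phenolate F3.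
- F3 is acylated by F2 to give 1-[2-(benzyloxy)-4-methoxyphenyl]-3-(2-hydroxy-3,4,5,6-tetramethoxyphenyl)propane-1,3-dione F4. Any O-acylated material rearranges to the same diketone under the excess base.
- Cyclodehydration of F4 with cat. p-TsOH in refluxing toluene gives flavone 16 directly, so step 8 is skipped as well.

**Step 9, C3 oxygenation with DMDO.**
- The risk is slow epoxidation of a hindered push-pull alkene, with competing oxidation of the benzylic C-H bonds or of the electron-rich rings when a large excess of oxidant is needed.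
- The fallback sets out from 16 and comes back at 18. It changes from electrophilic oxidation to deprotonation, borylation and oxidation.
- LiN(iPr)2 (1.3 equiv, THF, -78 °C) removes the acidic H-3 to give the 3-lithioflavone F5.
- B(OMe)3 traps F5 as the dimethyl flavon-3-ylboronate F6.
- AcOH and 30% H2O2 oxidise F6 in the same flask to flavonol 18.

**Step 11, selective 5-O-demethylation.**
- The risk is competing loss of the 3-OMe group, which also flanks the carbonyl, or of the 6-OMe group on over-reaction.
- Partial loss of the benzyl group is harmless, because it only produces 22 early.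
- The fallback sets out from 18 and comes back at 21. It moves the selectivity problem from demethylation to methylation.
- Flavonol 18, which has no 3-O-methyl group to lose, is treated with AlCl3 in MeCN and then warm dilute HCl. This gives 2'-benzyloxy-3,5-dihydroxy-6,7,8,4'-tetramethoxyflavone F7.
- MeI (1.05 equiv) with K2CO3 in acetone at rt then methylates only the more acidic, less strongly chelated 3-OH. The hydrogen-bonded 5-OH, flanked by the 6-OMe group, does not react, and the product is 21.

## Further compounds
F1 | step 7 | 2-(benzyloxy)-4-methoxybenzoic acid | COc1ccc(C(=O)O)c(OCc2ccccc2)c1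
F2 | step 7 | 2-(benzyloxy)-4-methoxybenzoyl chloride | COc1ccc(C(=O)Cl)c(OCc2ccccc2)c1
F3 | step 7 | dilithium enolate-phenolate of 2-hydroxy-3,4,5,6-tetramethoxyacetophenone | [Li]OC(=C)c1c(O[Li])c(OC)c(OC)c(OC)c1OC
F4 | step 7 | 1-[2-(benzyloxy)-4-methoxyphenyl]-3-(2-hydroxy-3,4,5,6-tetramethoxyphenyl)propane-1,3-dione | COc1ccc(C(=O)CC(=O)c2c(O)c(OC)c(OC)c(OC)c2OC)c(OCc2ccccc2)c1
F5 | step 9 | 2'-benzyloxy-3-lithio-5,6,7,8,4'-pentamethoxyflavone | COc1ccc(-c2oc3c(OC)c(OC)c(OC)c(OC)c3c(=O)c2[Li])c(OCc2ccccc2)c1
F6 | step 9 | dimethyl (2'-benzyloxy-5,6,7,8,4'-pentamethoxyflavon-3-yl)boronate | COc1ccc(-c2oc3c(OC)c(OC)c(OC)c(OC)c3c(=O)c2B(OC)OC)c(OCc2ccccc2)c1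
F7 | step 11 | 2'-benzyloxy-3,5-dihydroxy-6,7,8,4'-tetramethoxyflavone | COc1ccc(-c2oc3c(OC)c(OC)c(OC)c(O)c3c(=O)c2O)c(OCc2ccccc2)c1
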